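**Retrosynthetic overview**
1. Nakijiquinone J (30) comes from (S)-2-methylbutylamine (29) and hydroxy-methoxyquinone 28, which comes from tetramethoxyarene 26 by ceric oxidation and site-selective hydrolysis; the quinone is unveiled last.
2. Feature used: in ring B (C5–C10) the C9–C10 bond lies next to the ring-fusion alkene C5=C6. With the C9 methyl read as CO2H (acid 22), C9(CO2H)–C10–C5=C6 is a γ,δ-unsaturated acid, the Claisen retron.
3. Key disconnection C9–C10: Ireland–Claisen ring contraction of δ-lactone 18 (lactone C3/C4/C5/C6 become C9/C8/C7/C6; cyclohexenyl C1'/C2' become C5/C10). It closes ring B and sets C9 and C10 from the lactone carbinol centre; C8 is carried through.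
4. Lactone 18 comes from benzylation (bromide 16, made from 12) of lactone 11, which comes from anti methylcuprate addition to dihydropyranone 9, made by allylation, acryloylation and RCM of enal 5 (Shapiro formylation of 1).
5. Ring order: ring A is bought; lactone ring (step 5); ring B (step 11); quinone ring from the arene (step 15).

Key step: step 11

Remark: decalin atoms are numbered C1–C3 (ring A CH2), C4 (CMe2), C5=C6, C7, C8 (CHMe), C9 (quaternary), C10 (fusion CH), C11 (benzylic CH2). Lactone atoms are O1, C2(=O), C3–C6; the cyclohexenyl alkene carbons are C1' (on C6) and C2'. (+)-Ipc2B(allyl) means the reagent derived from (−)-α-pinene.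

**Step 1**
Reactants: 1 2,2-dimethylcyclohexanone; 2 2,4,6-triisopropylbenzenesulfonohydrazide
Product: 3 (E)-N'-(2,2-dimethylcyclohexylidene)-2,4,6-triisopropylbenzenesulfonohydrazide
Conditions: cat. conc. HCl, MeCN, rt
Reagents that add atoms: none
Why: Acid-catalysed hydrazone condensation; only the CH2 side of the ketone carries α-hydrogens, so the later vinyl anion can form in one position only.

**Step 2**
Reactants: 3 trisylhydrazone
Product: 5 6,6-dimethylcyclohex-1-ene-1-carbaldehyde, via (6,6-dimethylcyclohex-1-en-1-yl)lithium 4 (not isolated)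
Conditions: n-BuLi (2.2 equiv), TMEDA, hexane–THF, −78 → 0 °C; DMF, −78 °C → rt; H2O
Reagents that add atoms: N,N-dimethylformamide, CN(C)C=O; n-butyllithium, [Li]CCCC (lithium of 4 only)
Why: Shapiro reaction (dianion, loss of sulfinate and N2) gives the vinyllithium, which is formylated by DMF.

**Step 3**
Reactants: 5 6,6-dimethylcyclohex-1-ene-1-carbaldehyde
Product: 7 (R)-1-(6,6-dimethylcyclohex-1-en-1-yl)but-3-en-1-ol, via its diisopinocampheylborinate 6 (not isolated)
Conditions: (+)-Ipc2B(allyl), Et2O, −78 °C; then 3 M NaOH, 30% H2O2, rt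
Reagents that add atoms: (+)-B-allyldiisopinocampheylborane, C=CCB([C@H]1C[C@H]2C[C@@H]([C@@H]1C)C2(C)C)[C@H]1C[C@H]2C[C@@H]([C@@H]1C)C2(C)C
Why: Brown allylation through a chair Zimmerman–Traxler transition state; the (−)-α-pinene-derived reagent should deliver allyl to the Re face of the enal and set the (R) carbinol centre, the later lactone C6.

**Step 4**
Reactants: 7 (R)-homoallylic alcohol
Product: 8 (R)-1-(6,6-dimethylcyclohex-1-en-1-yl)but-3-en-1-yl acrylate
Conditions: acryloyl chloride, Et3N, cat. DMAP, CH2Cl2, 0 °C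
Reagents that add atoms: acryloyl chloride, C=CC(=O)Cl
Why: O-acylation of a secondary alcohol with an acid chloride; the stereocentre is not involved.

**Step 5**
Reactants: 8 acrylate
Product: 9 (R)-6-(6,6-dimethylcyclohex-1-en-1-yl)-5,6-dihydro-2H-pyran-2-one
Conditions: Grubbs second-generation catalyst (5 mol%), CH2Cl2 (high dilution), 40 °C
Reagents that add atoms: none
Why: Ring-closing metathesis of the two terminal alkenes gives the six-membered unsaturated lactone; the trisubstituted ring alkene should not take part.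

**Step 6**
Reactants: 9 dihydropyranone
Product: 11 (4S,6R)-6-(6,6-dimethylcyclohex-1-en-1-yl)-4-methyltetrahydro-2H-pyran-2-one (methyl trans to the alkenyl group), via lactone lithium enolate 10 (not isolated)
Conditions: Me2CuLi (from MeLi and CuI), Et2O, −78 → −30 °C; aq. NH4Cl
Reagents that add atoms: lithium dimethylcuprate, [Li+].C[Cu-]C (made in the flask from methyllithium, C[Li], and CuI)
Why: Cuprate conjugate addition to the enoate; axial attack on the half-chair anti to the pseudo-equatorial C6 substituent should give the 4,6-trans lactone and set C4 (later C8).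

**Step 7**
Reactants: 12 1,2,4,5-tetramethoxybenzene
Product: 14 2,3,5,6-tetramethoxybenzaldehyde, via (2,3,5,6-tetramethoxyphenyl)lithium 13 (not isolated)
Conditions: n-BuLi, THF, 0 °C → rt; DMF, 0 °C; H2O
Reagents that add atoms: N,N-dimethylformamide, CN(C)C=O; n-butyllithium, [Li]CCCC (lithium of 13 only)
Why: Directed ortho-lithiation at the C–H flanked by two methoxy groups, then formylation.

**Step 8**
Reactants: 14 2,3,5,6-tetramethoxybenzaldehyde
Product: 15 (2,3,5,6-tetramethoxyphenyl)methanol
Conditions: NaBH4, MeOH, 0 °C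
Reagents that add atoms: none
Why: Borohydride reduction of an aryl aldehyde.

**Step 9**
Reactants: 15 benzylic alcohol
Product: 16 2,3,5,6-tetramethoxybenzyl bromide
Conditions: PBr3, Et2O, 0 °C; used at once
Reagents that add atoms: phosphorus tribromide, BrP(Br)Br
Why: Bromination of a benzylic alcohol through its phosphite ester.

**Step 10**
Reactants: 11 lactone; 16 benzylic bromide
Product: 18 (3R,4S,6R)-6-(6,6-dimethylcyclohex-1-en-1-yl)-4-methyl-3-(2,3,5,6-tetramethoxybenzyl)tetrahydro-2H-pyran-2-one, via lactone sodium enolate 17 (not isolated)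
Conditions: NaHMDS, THF, −78 °C; then 16, −78 → −40 °C
Reagents that add atoms: sodium bis(trimethylsilyl)amide, C[Si](C)(C)N([Na])[Si](C)(C)C (sodium of 17 only)
Why: Kinetic enolate alkylation (SN2) of the sodium enolate with a reactive benzylic bromide; the benzyl group should enter anti to the C4 methyl, but this centre is erased on enolisation in step 11.

**Step 11**
Reactants: 18 benzylated lactone
Product: 22 (1S,2S,8aR)-2,5,5-trimethyl-1-(2,3,5,6-tetramethoxybenzyl)-1,2,3,5,6,7,8,8a-octahydronaphthalene-1-carboxylic acid (the C9 carboxylic acid), via the lithium enolate of the benzylated lactone 19 (not isolated), via its tert-butyldimethylsilyl ketene acetal 20 (not isolated), via the tert-butyldimethylsilyl ester of the acid 21 (not isolated)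
Conditions: LDA, THF, −78 °C; TBSCl, HMPA, −78 → 0 °C; solvent change to PhMe, 110 °C (sealed tube); then AcOH–H2O–THF, rt (no strong acid)
Reagents that add atoms: tert-butyldimethylsilyl chloride, CC(C)(C)[Si](C)(C)Cl (silyl group of 20 and 21 only); lithium diisopropylamide, CC(C)N([Li])C(C)C (lithium of 19 only)
Why: The endocyclic silyl ketene acetal 20 (C3=C2) and the ring A alkene (C1'=C2') should undergo a concerted [3,3]-sigmatropic shift in which C3–C2' (C9–C10) forms, O1–C6 breaks and the alkene moves to C6=C1' (C5=C6); this is the Ireland–Claisen ring contraction known for 6-alkenyl δ-lactones. Ring B (C5–C6–C7–C8–C9–C10) closes as a six-membered carbocycle by this pericyclic contraction, through a boat-like, bicyclo[2.2.2]-shaped transition state, because the two-carbon tether C4–C5 cannot span a chair. C9 and C10 are set by suprafacial chirality transfer from the (6R) carbinol centre: the acetal carbon can be reached only on the lactone face that carries the cyclohexenyl group, and with the ring A CH2 (C1) pointing outward the new bond leaves the arylmethyl group cis to H10 and the carboxyl trans to it. C8 is untouched and, being trans to the alkenyl group in 18, ends cis to the carboxyl. The step needs the rearrangement to outrun ionisation of the allylic C6–O bond; the neutral silyl ketene acetal and the non-polar solvent are chosen for this, and the alkene position is fixed by the mechanism, so no Δ5(10) isomer can arise.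

**Step 12**
Reactants: 22 C9 carboxylic acid
Product: 23 [(1S,2S,8aR)-2,5,5-trimethyl-1-(2,3,5,6-tetramethoxybenzyl)-1,2,3,5,6,7,8,8a-octahydronaphthalen-1-yl]methanol
Conditions: LiAlH4, THF, reflux; Fieser work-up
Reagents that add atoms: none
Why: Hydride reduction of a hindered carboxylic acid to the primary alcohol; alkene and aryl ethers are inert.

**Step 13**
Reactants: 23 neopentyl alcohol
Product: 24 (1S,2S,8aR)-2,5,5-trimethyl-1-(2,3,5,6-tetramethoxybenzyl)-1,2,3,5,6,7,8,8a-octahydronaphthalene-1-carbaldehyde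
Conditions: Dess–Martin periodinane, CH2Cl2, 0 °C → rt
Reagents that add atoms: none
Why: Dess–Martin oxidation of a primary alcohol; the aldehyde has no α-hydrogen and cannot epimerise.

**Step 14**
Reactants: 24 aldehyde
Product: 26 3-{[(1R,2S,8aS)-1,2,5,5-tetramethyl-1,2,3,5,6,7,8,8a-octahydronaphthalen-1-yl]methyl}-1,2,4,5-tetramethoxybenzene, via the hydrazone of the aldehyde 25 (not isolated)
Conditions: N2H4·H2O, KOH, diethylene glycol, 130 °C then 200 °C
Reagents that add atoms: hydrazine (as hydrate), NN (nitrogen of 25 only)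
Why: Wolff–Kishner reduction (Huang-Minlon procedure) converts the angular formyl group into the C9 methyl; C9 is quaternary, so no stereocentre is at risk.

**Step 15**
Reactants: 26 tetramethoxyarene
Product: 27 2,5-dimethoxy-3-{[(1R,2S,8aS)-1,2,5,5-tetramethyl-1,2,3,5,6,7,8,8a-octahydronaphthalen-1-yl]methyl}cyclohexa-2,5-diene-1,4-dione
Conditions: (NH4)2Ce(NO3)6, MeCN–H2O, 0 °C
Reagents that add atoms: water, O
Why: Ceric oxidative demethylation of a para-dimethoxy pair to the p-quinone; the two para pairs are equivalent by the symmetry of the arene, so one quinone should form.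

**Step 16**
Reactants: 27 dimethoxyquinone
Product: 28 2-hydroxy-5-methoxy-3-{[(1R,2S,8aS)-1,2,5,5-tetramethyl-1,2,3,5,6,7,8,8a-octahydronaphthalen-1-yl]methyl}cyclohexa-2,5-diene-1,4-dione
Conditions: KOH, MeOH–H2O, rt; dilute HCl to pH 3–4
Reagents that add atoms: potassium hydroxide, [K+].[OH-]
Why: Addition–elimination of hydroxide at a vinylogous ester; by analogy with other 3-alkyl-2,5-dimethoxybenzoquinones of this class, the methoxy group next to the C11 substituent is twisted out of conjugation and should be replaced, and the resulting hydroxyquinone anion resists a second attack.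

**Step 17**
Reactants: 28 hydroxy-methoxyquinone; 29 (S)-2-methylbutan-1-amine
Product: 30 nakijiquinone J
Conditions: NaHCO3, EtOH, rt; dilute HCl to pH 4
Reagents that add atoms: none
Why: Addition–elimination of the primary amine at the remaining methoxy-bearing carbon (vinylogous ester to vinylogous amide); the amine stereocentre is not touched.

**Compound list**
1 | 2,2-dimethylcyclohexanone | CC1(C)CCCCC1=O | starting material
2 | 2,4,6-triisopropylbenzenesulfonohydrazide | CC(C)c1cc(C(C)C)c(S(=O)(=O)NN)c(C(C)C)c1 | starting material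
3 | (E)-N'-(2,2-dimethylcyclohexylidene)-2,4,6-triisopropylbenzenesulfonohydrazide | CC(C)c1cc(C(C)C)c(S(=O)(=O)N/N=C2\CCCCC2(C)C)c(C(C)C)c1 | intermediate
4 | (6,6-dimethylcyclohex-1-en-1-yl)lithium | [Li]C1=CCCCC1(C)C | intermediate
5 | 6,6-dimethylcyclohex-1-ene-1-carbaldehyde | O=CC1=CCCCC1(C)C | intermediate
6 | diisopinocampheylborinate of alcohol 7 | C=CC[C@@H](OB([C@H]1C[C@H]2C[C@@H]([C@@H]1C)C2(C)C)[C@H]1C[C@H]2C[C@@H]([C@@H]1C)C2(C)C)C1=CCCCC1(C)C | intermediate
7 | (R)-1-(6,6-dimethylcyclohex-1-en-1-yl)but-3-en-1-ol | C=CC[C@@H](O)C1=CCCCC1(C)C | intermediate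
8 | (R)-1-(6,6-dimethylcyclohex-1-en-1-yl)but-3-en-1-yl acrylate | C=CC[C@@H](OC(=O)C=C)C1=CCCCC1(C)C | intermediate
9 | (R)-6-(6,6-dimethylcyclohex-1-en-1-yl)-5,6-dihydro-2H-pyran-2-one | O=C1C=CC[C@H](C2=CCCCC2(C)C)O1 | intermediate
10 | lithium enolate of lactone 11 | [Li]OC1=C[C@@H](C)C[C@H](C2=CCCCC2(C)C)O1 | intermediate
11 | (4S,6R)-6-(6,6-dimethylcyclohex-1-en-1-yl)-4-methyltetrahydro-2H-pyran-2-one | O=C1O[C@@H](C2=CCCCC2(C)C)C[C@H](C)C1 | intermediate
12 | 1,2,4,5-tetramethoxybenzene | COc1cc(OC)c(OC)cc1OC | starting material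
13 | (2,3,5,6-tetramethoxyphenyl)lithium | [Li]c1c(OC)c(OC)cc(OC)c1OC | intermediate
14 | 2,3,5,6-tetramethoxybenzaldehyde | O=Cc1c(OC)c(OC)cc(OC)c1OC | intermediate
15 | (2,3,5,6-tetramethoxyphenyl)methanol | OCc1c(OC)c(OC)cc(OC)c1OC | intermediate
16 | 2,3,5,6-tetramethoxybenzyl bromide | BrCc1c(OC)c(OC)cc(OC)c1OC | intermediate
17 | sodium enolate of lactone 11 | [Na]OC1=C[C@@H](C)C[C@H](C2=CCCCC2(C)C)O1 | intermediate
18 | (3R,4S,6R)-6-(6,6-dimethylcyclohex-1-en-1-yl)-4-methyl-3-(2,3,5,6-tetramethoxybenzyl)tetrahydro-2H-pyran-2-one | O=C1O[C@@H](C2=CCCCC2(C)C)C[C@H](C)[C@H]1Cc3c(OC)c(OC)cc(OC)c3OC | intermediate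
19 | lithium enolate of lactone 18 | [Li]OC1=C(Cc3c(OC)c(OC)cc(OC)c3OC)[C@@H](C)C[C@H](C2=CCCCC2(C)C)O1 | intermediate
20 | tert-butyldimethylsilyl ketene acetal of lactone 18 | CC(C)(C)[Si](C)(C)OC1=C(Cc3c(OC)c(OC)cc(OC)c3OC)[C@@H](C)C[C@H](C2=CCCCC2(C)C)O1 | intermediate
21 | tert-butyldimethylsilyl ester of acid 22 | COc1cc(OC)c(OC)c(C[C@@]2(C(=O)O[Si](C)(C)C(C)(C)C)[C@@H]3CCCC(C)(C)C3=CC[C@@H]2C)c1OC | intermediate
22 | (1S,2S,8aR)-2,5,5-trimethyl-1-(2,3,5,6-tetramethoxybenzyl)-1,2,3,5,6,7,8,8a-octahydronaphthalene-1-carboxylic acid | COc1cc(OC)c(OC)c(C[C@@]2(C(=O)O)[C@@H]3CCCC(C)(C)C3=CC[C@@H]2C)c1OC | intermediate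
23 | [(1S,2S,8aR)-2,5,5-trimethyl-1-(2,3,5,6-tetramethoxybenzyl)-1,2,3,5,6,7,8,8a-octahydronaphthalen-1-yl]methanol | COc1cc(OC)c(OC)c(C[C@@]2(CO)[C@@H]3CCCC(C)(C)C3=CC[C@@H]2C)c1OC | intermediate
24 | (1S,2S,8aR)-2,5,5-trimethyl-1-(2,3,5,6-tetramethoxybenzyl)-1,2,3,5,6,7,8,8a-octahydronaphthalene-1-carbaldehyde | COc1cc(OC)c(OC)c(C[C@@]2(C=O)[C@@H]3CCCC(C)(C)C3=CC[C@@H]2C)c1OC | intermediate
25 | hydrazone of aldehyde 24 | COc1cc(OC)c(OC)c(C[C@@]2(/C=N/N)[C@@H]3CCCC(C)(C)C3=CC[C@@H]2C)c1OC | intermediate
26 | 3-{[(1R,2S,8aS)-1,2,5,5-tetramethyl-1,2,3,5,6,7,8,8a-octahydronaphthalen-1-yl]methyl}-1,2,4,5-tetramethoxybenzene | COc1cc(OC)c(OC)c(C[C@@]2(C)[C@@H]3CCCC(C)(C)C3=CC[C@@H]2C)c1OC | intermediate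
27 | 2,5-dimethoxy-3-{[(1R,2S,8aS)-1,2,5,5-tetramethyl-octahydronaphthalen-1-yl]methyl}-1,4-benzoquinone | COC1=CC(=O)C(OC)=C(C[C@@]2(C)[C@@H]3CCCC(C)(C)C3=CC[C@@H]2C)C1=O | intermediate
28 | 2-hydroxy-5-methoxy-3-{[(1R,2S,8aS)-1,2,5,5-tetramethyl-octahydronaphthalen-1-yl]methyl}-1,4-benzoquinone | COC1=CC(=O)C(O)=C(C[C@@]2(C)[C@@H]3CCCC(C)(C)C3=CC[C@@H]2C)C1=O | intermediate
29 | (S)-2-methylbutan-1-amine | CC[C@H](C)CN | starting material
30 | nakijiquinone J | CC[C@H](C)CNC1=CC(=O)C(O)=C(C[C@@]2(C)[C@@H]3CCCC(C)(C)C3=CC[C@@H]2C)C1=O | target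

**Step count**
Total: 17 steps. Longest linear sequence: 14 steps (steps 1–6 and 10–17); steps 7–9 form the three-step side branch to bromide 16.

**Steps most likely to fail**

Step 11 (key step). Enolisation and O-silylation at the hindered α-carbon may be incomplete. On heating, the fully substituted acetal carbon may fail to reach C10 in the strained boat, so that ionisation of the allylic C6–O bond and elimination to a dienoic acid outrun the [3,3] shift. The fallback takes the quaternary-centre construction out of the pericyclic step. It sets out from lactone 11: its lithium enolate 10 (LDA, THF, −78 °C) is silylated (TBSCl, HMPA) to the less hindered, trisubstituted tert-butyldimethylsilyl ketene acetal F1. Heating F1 in toluene should bring about the same ring contraction in its α-unsubstituted, directly precedented form and give the tert-butyldimethylsilyl ester F2 of the C9–H decalin acid. Mild aqueous acetic acid then converts F2 into the C9–H acid (1S,2S,8aS)-2,5,5-trimethyl-1,2,3,5,6,7,8,8a-octahydronaphthalene-1-carboxylic acid F3. Double deprotonation of F3 (LDA, 2.2 equiv, THF–HMPA) gives the dilithium enediolate F4. F4 should be alkylated by bromide 16 on the ring face opposite both the C8 methyl and the C10–C1 bond, giving acid 22, where the route is rejoined.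

Step 14 (Wolff–Kishner). Hydrazone formation at the neopentyl aldehyde may be slow, and at 200 °C in KOH azine formation or partial cleavage of the aryl methyl ethers may compete. The fallback is a radical deoxygenation at the alcohol stage, which also saves the oxidation. It sets out from alcohol 23: NaH, CS2 and MeI in THF give the S-methyl xanthate F5. Heating F5 with Bu3SnH and AIBN in xylene at 140 °C (Barton–McCombie deoxygenation) should then give 26, where the route is rejoined. F5 has no β-hydrogen, so thermal Chugaev elimination cannot compete.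

Step 16 (site-selective hydrolysis). Hydroxide may not discriminate well enough between the two vinylogous esters, or may hydrolyse both. The fallback removes the need for selective hydrolysis and lets the amine choose the site. It sets out from 27: exhaustive hydrolysis (2 M NaOH, MeOH–H2O, 60 °C, then acidification) gives the 2,5-dihydroxy-3-alkyl-1,4-benzoquinone F6. Condensation of F6 with amine 29 (EtOH, cat. AcOH, 60 °C) should occur at the unhindered vinylogous acid carbon next to the ring C–H, as known for 2,5-dihydroxy-3-alkylbenzoquinones, because the position next to the bulky decalinylmethyl group is shielded. This gives the target 30 directly.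

**Further compounds**
F1 | step 11 | tert-butyldimethylsilyl ketene acetal of lactone 11 | CC(C)(C)[Si](C)(C)OC1=C[C@@H](C)C[C@H](C2=CCCCC2(C)C)O1
F2 | step 11 | tert-butyldimethylsilyl ester of acid F3 | CC(C)(C)[Si](C)(C)OC(=O)[C@@H]1[C@@H]2CCCC(C)(C)C2=CC[C@@H]1C
F3 | step 11 | (1S,2S,8aS)-2,5,5-trimethyl-1,2,3,5,6,7,8,8a-octahydronaphthalene-1-carboxylic acid | OC(=O)[C@@H]1[C@@H]2CCCC(C)(C)C2=CC[C@@H]1C
F4 | step 11 | dilithium enediolate of acid F3 | [Li]OC(O[Li])=C1[C@@H]2CCCC(C)(C)C2=CC[C@@H]1C
F5 | step 14 | O-alkyl S-methyl xanthate of alcohol 23 | COc1cc(OC)c(OC)c(C[C@@]2(COC(=S)SC)[C@@H]3CCCC(C)(C)C3=CC[C@@H]2C)c1OC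
F6 | step 16 | 2,5-dihydroxy-3-{[(1R,2S,8aS)-1,2,5,5-tetramethyl-octahydronaphthalen-1-yl]methyl}-1,4-benzoquinone | OC1=CC(=O)C(O)=C(C[C@@]2(C)[C@@H]3CCCC(C)(C)C3=CC[C@@H]2C)C1=O
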